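**Retrosynthetic overview**

- Feature: the bicyclo[2.2.2]oct-2-ene core (C2, C3, C4, C5, C21, C22, C23, C24) shares its C5–C21 edge with the δ-lactone. C21–C22 joins the lactone β-carbon to one terminus of a 2-methyl-5-isopropylcyclohexa-1,3-diene; C4–C5 joins the α-carbon to the other terminus and is allylic to C2=C3. The core is therefore the formal adduct of (R)-α-phellandrene and (+)-altholactone.
- C4–C5 is cut by a retro-1,3-shift that puts C5 back on C2, giving a vinylcyclobutane. C21–C22 and C2–C5 are then cut by a triplet-sensitised crossed [2+2] between the C22=C2 bond of the diene and the enoate of silylated altholactone.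
- Altholactone: tetrahydrofuran by 5-endo opening of a phenyl epoxide by the oxygen on C20, pyranone by ring-closing metathesis, C9/C20 syn-dioxygen unit by alkoxyallylboration of the epoxy aldehyde from (2S,3S)-3-phenylglycidol. The epoxide is carried from the start so that its configuration is never left to substrate control.
- Ring order: oxirane (purchased) → dihydropyranone → tetrahydrofuran → cyclobutane → bicyclo[2.2.2]octene.

Key step: step 8

Remark: atom labels (C1–C27, O19) follow the order of the target SMILES. (2S,3S)-3-Phenylglycidol (the Sharpless epoxidation product of cinnamyl alcohol with L-(+)-tartrate), (R)-(−)-α-phellandrene and (+)-B-methoxydiisopinocampheylborane are taken as purchased.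

**Route**

Step 1
Reactants: 1 (2S,3S)-3-phenylglycidol
Product: 2 (2R,3S)-3-phenyloxirane-2-carbaldehyde
Conditions: TEMPO (10 mol%), PhI(OAc)2 (1.1 equiv), CH2Cl2, 0 °C → rt; NaHCO3 wash; used at once
Reagents that add atoms: none
Why: Oxoammonium (TEMPO) oxidation of a primary alcohol stops at the aldehyde under non-basic conditions that leave the trans-epoxide and its two stereocentres (future C10 and C12) untouched.

Step 2
Reactants: 3 allyl alcohol
Product: 4 allyl methoxymethyl ether
Conditions: MOMCl (1.2 equiv), iPr2NEt, CH2Cl2, 0 °C → rt; distil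
Reagents that add atoms: chloromethyl methyl ether (MOMCl), COCCl
Why: O-Alkylation of the alcohol by the α-chloro ether under amine base (MOM protection) is routine and creates no stereocentre.

Step 3
Reactants: 2 (2R,3S)-3-phenyloxirane-2-carbaldehyde; 4 allyl methoxymethyl ether
Product: 7 (1R,2S)-2-(methoxymethoxy)-1-[(2S,3S)-3-phenyloxiran-2-yl]but-3-en-1-ol, via (Z)-γ-(methoxymethoxy)allyl-bis[(+)-isopinocampheyl]borane 5 (not isolated), via O-diisopinocampheylboryl ether of alcohol 7 6 (not isolated)
Conditions: 4, s-BuLi, THF, −78 °C; (+)-Ipc2BOMe; BF3·OEt2; then 2, −78 °C, 3 h; ethanolamine, Et2O, rt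
Reagents that add atoms: none
Why: Brown asymmetric (Z)-γ-alkoxyallylboration: the Z-allylborane 5 reacts through a closed chair transition state that turns the Z geometry into the syn relationship, and the (+)-Ipc ligands (from (−)-α-pinene) send the allyl group to the Re face of the aldehyde, so the carbinol (C9) and ether (C20) centres are set under reagent control; the base-free ethanolamine work-up avoids Payne rearrangement of the epoxy alcohol.

Step 4
Reactants: 7 (1R,2S)-2-(methoxymethoxy)-1-[(2S,3S)-3-phenyloxiran-2-yl]but-3-en-1-ol
Product: 8 (1R,2S)-2-(methoxymethoxy)-1-[(2R,3S)-3-phenyloxiran-2-yl]but-3-en-1-yl prop-2-enoate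
Conditions: acryloyl chloride, iPr2NEt, DMAP (cat.), CH2Cl2, −20 → 0 °C
Reagents that add atoms: acryloyl chloride, C=CC(Cl)=O
Why: DMAP-catalysed acylation of the secondary alcohol at low temperature touches no stereocentre and leaves the epoxide and acetal intact.

Step 5
Reactants: 8 (1R,2S)-2-(methoxymethoxy)-1-[(2R,3S)-3-phenyloxiran-2-yl]but-3-en-1-yl prop-2-enoate
Product: 9 (5S,6R)-5-(methoxymethoxy)-6-[(2R,3S)-3-phenyloxiran-2-yl]-5,6-dihydro-2H-pyran-2-one
Conditions: Grubbs II (5 mol%), CH2Cl2 (5 mM), 40 °C
Reagents that add atoms: none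
Why: Ring-closing metathesis of the acrylate with the terminal vinyl group closes the six-membered α,β-unsaturated lactone with loss of ethylene, and epoxides and acetals are inert to the ruthenium carbene.

Step 6
Reactants: 9 (5S,6R)-5-(methoxymethoxy)-6-[(2R,3S)-3-phenyloxiran-2-yl]-5,6-dihydro-2H-pyran-2-one
Product: 11 (+)-altholactone, via altholactone 3-O-methoxymethyl ether 10 (not isolated)
Conditions: BF3·OEt2 (0.2 equiv), CH2Cl2, −40 → 0 °C; then TFA–H2O (9:1), 0 °C → rt
Reagents that add atoms: none
Why: Lewis-acid epoxide opening with acetal-oxygen participation (5-endo cyclo-etherification): the MOM-bearing oxygen on C20 attacks the activated benzylic epoxide carbon with inversion (setting C12, phenyl trans to the C10 oxygen), the methoxymethyl group passes to the new C10 alkoxide to give 10, and the aqueous acid stage hydrolyses that acetal.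

Step 7
Reactants: 11 (+)-altholactone
Product: 12 altholactone tert-butyldimethylsilyl ether
Conditions: TBSCl, imidazole, DMF, rt
Reagents that add atoms: tert-butyldimethylsilyl chloride (TBSCl), CC(C)(C)[Si](C)(C)Cl
Why: Imidazole-promoted silylation of the secondary alcohol is routine and masks the only protic group before the Lewis-acid step.

Step 8
Reactants: 12 altholactone tert-butyldimethylsilyl ether; 13 (R)-α-phellandrene
Product: 14 cis-anti-cis vinylcyclobutane photoadduct (TBS ether)
Conditions: [Ir(dF(CF3)ppy)2(dtbbpy)]PF6 (1 mol%), 450 nm LEDs, degassed CH2Cl2 (12 at 0.2 M), 13 (4 equiv) added over 12 h by syringe pump, 0–20 °C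
Reagents that add atoms: none
Why: The sensitiser (triplet energy about 61 kcal/mol) can pass its energy only to the cyclohexadiene (about 53 kcal/mol; the enoate lies above 70), and under visible light neither partner absorbs, so the singlet ring opening of the diene is avoided. The diene triplet adds through its CH2-flanked terminus C22 to the enoate β-carbon C21 and gives a triplet 1,4-biradical made of a methyl-terminated (tertiary) allyl radical C2–C3–C4 and an α-acyl radical at C5; after intersystem crossing the pair couples at C2 to close the four-membered ring, while coupling at C4 would give 15 directly and is harmless. The closest known reaction type is the triplet-sensitised crossed [2+2] photocycloaddition of 1,3-dienes with electron-poor alkenes. C21 is set by the cis-fused tetrahydrofuran, which leaves only the lactone face anti to O19 open, and C22 by pseudo-axial attack on the diene face anti to the isopropyl group on C24; C2 and C5 follow from the two-atom tether, which allows only cis fusion to both six-membered rings, and the two facial preferences together give the cis-anti-cis adduct. The step needs cross- over homo-coupling, which the electrophilic enoate held in constant excess over the slowly added diene should secure, and C22-over-C4 regioselectivity, which the tertiary allyl radical and the less hindered terminus favour.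

Step 9
Reactants: 14 cis-anti-cis vinylcyclobutane photoadduct (TBS ether)
Product: 15 target tert-butyldimethylsilyl ether (bicyclo[2.2.2]octene lactone)
Conditions: EtAlCl2 (1.2 equiv), CH2Cl2, −78 → 0 °C; cold 1 M HCl quench
Reagents that add atoms: none
Why: Lewis-acid-promoted vinylcyclobutane-to-cyclohexene 1,3-shift, known for 2-vinylcyclobutyl carbonyl compounds with a tertiary allylic ring carbon: carbonyl complexation heterolyses the strained quaternary allylic C2–C5 bond to an aluminium enolate and an allyl cation, which reclose at C4 to the strain-free bicyclo[2.2.2]octene, and the C21–C22 tether holds C5 on the same ring face so that C4 and C5 are set while C21, C22 and C24 are untouched.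

Step 10
Reactants: 15 target tert-butyldimethylsilyl ether (bicyclo[2.2.2]octene lactone)
Product: 16 CNP0249919.1
Conditions: HF·pyridine, pyridine, THF, 0 °C → rt
Reagents that add atoms: none
Why: Fluoride cleavage of the silyl ether under buffered non-basic conditions spares the lactone, the C5 centre α to the carbonyl and the trisubstituted alkene.

**Compound list**

1 | (2S,3S)-3-phenylglycidol | OC[C@@H]1O[C@H]1c2ccccc2 | starting material
2 | (2R,3S)-3-phenyloxirane-2-carbaldehyde | O=C[C@@H]1O[C@H]1c2ccccc2 | intermediate
3 | allyl alcohol | C=CCO | starting material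
4 | allyl methoxymethyl ether | C=CCOCOC | intermediate
5 | (Z)-γ-(methoxymethoxy)allyl-bis[(+)-isopinocampheyl]borane | COCO/C=C\CB([C@H]1C[C@H]2C[C@@H]([C@@H]1C)C2(C)C)[C@H]3C[C@H]4C[C@@H]([C@@H]3C)C4(C)C | intermediate
6 | O-diisopinocampheylboryl ether of alcohol 7 | C=C[C@H](OCOC)[C@@H](OB([C@H]1C[C@H]2C[C@@H]([C@@H]1C)C2(C)C)[C@H]3C[C@H]4C[C@@H]([C@@H]3C)C4(C)C)[C@@H]5O[C@H]5c6ccccc6 | intermediate
7 | (1R,2S)-2-(methoxymethoxy)-1-[(2S,3S)-3-phenyloxiran-2-yl]but-3-en-1-ol | C=C[C@H](OCOC)[C@@H](O)[C@@H]1O[C@H]1c2ccccc2 | intermediate
8 | (1R,2S)-2-(methoxymethoxy)-1-[(2R,3S)-3-phenyloxiran-2-yl]but-3-en-1-yl prop-2-enoate | C=C[C@H](OCOC)[C@@H](OC(=O)C=C)[C@@H]1O[C@H]1c2ccccc2 | intermediate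
9 | (5S,6R)-5-(methoxymethoxy)-6-[(2R,3S)-3-phenyloxiran-2-yl]-5,6-dihydro-2H-pyran-2-one | O=C1O[C@@H]([C@@H]2O[C@H]2c3ccccc3)[C@@H](OCOC)C=C1 | intermediate
10 | altholactone 3-O-methoxymethyl ether, (2R,3R,3aR,7aS)-3-(methoxymethoxy)-2-phenyl-2,3,3a,7a-tetrahydro-5H-furo[3,2-b]pyran-5-one | O=C1O[C@H]2[C@H](OCOC)[C@@H](c3ccccc3)O[C@H]2C=C1 | intermediate
11 | (+)-altholactone, (2R,3R,3aS,7aS)-3-hydroxy-2-phenyl-2,3,3a,7a-tetrahydro-5H-furo[3,2-b]pyran-5-one | O=C1O[C@H]2[C@H](O)[C@@H](c3ccccc3)O[C@H]2C=C1 | intermediate
12 | altholactone tert-butyldimethylsilyl ether | O=C1O[C@H]2[C@H](O[Si](C)(C)C(C)(C)C)[C@@H](c3ccccc3)O[C@H]2C=C1 | intermediate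
13 | (R)-α-phellandrene | CC1=CC[C@@H](C=C1)C(C)C | starting material
14 | cis-anti-cis vinylcyclobutane photoadduct (TBS ether): cyclobutane C21–C22–C2–C5 cis-fused to the cyclohexene and to the lactone, the two six-membered rings anti across it, methyl on C2 and isopropyl on C24 on the cyclohexene face away from the cyclobutane | C[C@@]12C=C[C@@H](C(C)C)C[C@@H]1[C@@H]3[C@H]2C(=O)O[C@H]4[C@H](O[Si](C)(C)C(C)(C)C)[C@@H](c5ccccc5)O[C@@H]34 | intermediate
15 | target tert-butyldimethylsilyl ether: bicyclo[2.2.2]oct-2-ene with C6 and C20 endo (towards C2=C3), isopropyl on C24 syn to C2=C3, O19 anti to C22 | CC1=C[C@@H]2[C@@H]3C(=O)O[C@H]4[C@H](O[Si](C)(C)C(C)(C)C)[C@@H](c5ccccc5)O[C@H]4[C@@H]3[C@H]1C[C@@H]2C(C)C | intermediate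
16 | CNP0249919.1 | CC1=C[C@@H]2[C@@H]3C(=O)O[C@H]4[C@H](O)[C@@H](c5ccccc5)O[C@H]4[C@@H]3[C@H]1C[C@@H]2C(C)C | target

**Step count and risks**

Total steps: 10. Longest linear sequence: 9 steps (1 → 16 through steps 1 and 3–10; step 2 is a one-step side branch).

Steps most likely to fail:

1. Step 8. Coupling of the excited diene with ground-state diene may outrun addition to the lactone, and the first bond at C22 may form with low facial selectivity because the isopropyl group sits two atoms away. Fallback, setting out from 12 (with 13) and rejoining at 15: an uncatalysed Diels–Alder reaction under high pressure (about 12 kbar, CH2Cl2, rt → 50 °C). The concerted [4+2] engages both diene termini, so the isopropyl group on C24 blocks one face directly; the endo preference and the open lactone face anti to O19 then point to the same isomer 15 without passing through the cyclobutane. It makes no new compound (F0).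

2. Step 9. The allyl cation may lose a proton instead of closing (a ring-opened diene lactone), or the Lewis acid may ionise the benzylic C12–O19 bond or strip the silyl ether. Fallback, setting out from 14 and rejoining at 15: neutral thermolysis in degassed o-dichlorobenzene (sealed tube, BHT, about 180–200 °C). This is the classical homolytic vinylcyclobutane–cyclohexene rearrangement through the allyl/α-acyl biradical, in which no cation or acid is present; any cycloreversion to 12 and 13 is repaired by [4+2] recombination at that temperature. It makes no new compound (F0).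

3. Step 6. A hydride shift in the activated benzylic epoxide (Meinwald rearrangement) or an open benzylic cation may compete with oxygen participation and erode the inversion at C12, and the acetal hydrolysis may be incomplete. Fallback, setting out from 4 and rejoining at 11: the epoxide is made only after the acetal has been removed.
 - Borane 5, made from 4 as in step 3, is added to commercial trans-cinnamaldehyde to give (1E,3S,4S)-4-(methoxymethoxy)-1-phenylhexa-1,5-dien-3-ol F1.
 - Acryloylation gives (1E,3S,4S)-4-(methoxymethoxy)-1-phenylhexa-1,5-dien-3-yl prop-2-enoate F2.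
 - Ring-closing metathesis gives (5S,6S)-5-(methoxymethoxy)-6-[(E)-2-phenylethenyl]-5,6-dihydro-2H-pyran-2-one F3.
 - Aqueous HCl in THF removes the MOM group to give (5S,6S)-5-hydroxy-6-[(E)-2-phenylethenyl]-5,6-dihydro-2H-pyran-2-one F4.
 - Shi epoxidation with the L-fructose-derived ketone (the enantiomer of the usual catalyst; Oxone, buffered MeCN–water, 0 °C) should epoxidise only the styryl alkene, under reagent control, to (5S,6R)-5-hydroxy-6-[(2R,3S)-3-phenyloxiran-2-yl]-5,6-dihydro-2H-pyran-2-one F5.
 - Catalytic camphorsulfonic acid in CH2Cl2 closes the tetrahydrofuran by 5-endo attack of the free hydroxyl at the benzylic carbon to give 11.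

Further compounds
F0 | step 8 | none | none
F0 | step 9 | none | none
F1 | step 6 | (1E,3S,4S)-4-(methoxymethoxy)-1-phenylhexa-1,5-dien-3-ol | C=C[C@H](OCOC)[C@@H](O)/C=C/c1ccccc1
F2 | step 6 | (1E,3S,4S)-4-(methoxymethoxy)-1-phenylhexa-1,5-dien-3-yl prop-2-enoate | C=C[C@H](OCOC)[C@@H](OC(=O)C=C)/C=C/c1ccccc1
F3 | step 6 | (5S,6S)-5-(methoxymethoxy)-6-[(E)-2-phenylethenyl]-5,6-dihydro-2H-pyran-2-one | O=C1O[C@@H](/C=C/c2ccccc2)[C@@H](OCOC)C=C1
F4 | step 6 | (5S,6S)-5-hydroxy-6-[(E)-2-phenylethenyl]-5,6-dihydro-2H-pyran-2-one | O=C1O[C@@H](/C=C/c2ccccc2)[C@@H](O)C=C1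
F5 | step 6 | (5S,6R)-5-hydroxy-6-[(2R,3S)-3-phenyloxiran-2-yl]-5,6-dihydro-2H-pyran-2-one | O=C1O[C@@H]([C@@H]2O[C@H]2c3ccccc3)[C@@H](O)C=C1
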